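The route rests on disconnecting the single bond between C7, the exocyclic methine on the hydroxylated ring B, and C8, the first chain methine. The key step, a Heck alkenylation, exploits the fact that C7 is the unsubstituted terminus of the ring B diene C4=C5–C6=C7, flanked by quaternary C1. A C30 retro-polyenyl triflate is joined to the C7–H of a silyl-protected (S)-4-methylene-3,5,5-trimethylcyclohex-2-enol, and β-hydride elimination restores C6=C7 with the chain syn to C1. The triflate comes from commercial β-apo-8'-carotenal by ring dehydrogenation and O-triflation of its fully extended enolate, which shifts every double bond and turns the aldehyde carbon into C8.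

Key step: step 6

Remark: carotenoid numbering is used (ring B, the hydroxylated ring, is C1–C6 with oxygen on C3 and C7 exocyclic; primed numbers belong to the ring A half), and the ring B carbinol centre of the target is (S).

Step 1
Reactants: 1 all-trans-β-apo-8'-carotenal
Product: 3 3',4'-didehydro-β-apo-8'-carotenal, via 4'-bromo-β-apo-8'-carotenal 2 (not isolated)
Conditions: NBS (1.05 equiv), CH2Cl2, −20 °C, dark; then N-ethylmorpholine, 0 °C → rt
Reagents that add atoms: none
Why: Wohl–Ziegler-type allylic bromination should take place at the ring methylene C4', the only CH2 whose radical or cation is conjugated with the whole polyenal, and E2 dehydrobromination by the amine then gives the ring 1,3-diene, the same sequence that dehydrogenates retinoate esters to their 3,4-didehydro analogues.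

Step 2
Reactants: 3 3',4'-didehydro-β-apo-8'-carotenal
Product: 5 C30 retro-polyenyl triflate, via potassium polyenolate 4 (not isolated)
Conditions: KN(SiMe3)2 (0.97 equiv), THF, −78 → −20 °C; then PhNTf2, −78 → 0 °C; cold water work-up, dark, used at once
Reagents that add atoms: N-phenylbis(trifluoromethanesulfonimide) (PhNTf2), O=S(=O)(N(c1ccccc1)S(=O)(=O)C(F)(F)F)C(F)(F)F
Why: Vinylogous enolisation followed by O-sulfonylation (enol triflate formation) should, with a slight deficit of base allowing equilibration, remove a ring C2' proton because only that site gives the linearly conjugated polyenolate, and O-triflation of this enolate, whose new double bonds arise from the s-trans single bonds of 3, should give the all-trans triflate with oxygen trans to C10 and the chain syn to the ring CMe2 carbon.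

Step 3
Reactants: 6 2,6,6-trimethylcyclohex-2-ene-1,4-dione (ketoisophorone)
Product: 7 (4S)-4-hydroxy-2,6,6-trimethylcyclohex-2-en-1-one
Conditions: RuCl(p-cymene)[(S,S)-TsDPEN] (1 mol %), KOH (2 mol %), iPrOH, rt
Reagents that add atoms: none
Why: Noyori-type asymmetric transfer hydrogenation should reduce only the unhindered C4 carbonyl (C1 is shielded by the gem-dimethyl and vinylic methyl groups), the chiral ruthenium hydride delivering hydride to one face so that the (S)-carbinol, the future C3 of ring B, is expected from the (S,S)-ligand by analogy with aryl ketones, the antipodal ligand being used should the sense prove reversed.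

Step 4
Reactants: 7 (4S)-4-hydroxy-2,6,6-trimethylcyclohex-2-en-1-one
Product: 8 (4S)-4-(tert-butyldimethylsilyloxy)-2,6,6-trimethylcyclohex-2-en-1-one
Conditions: TBSOTf, 2,6-lutidine, CH2Cl2, −78 °C
Reagents that add atoms: tert-butyldimethylsilyl triflate (TBSOTf), CC(C)(C)[Si](C)(C)OS(=O)(=O)C(F)(F)F
Why: Silylation of the secondary alcohol is faster than any enolisation of the enone under these conditions, and the silyl ether is chosen because zerovalent palladium does not ionise it as it would an allylic ester and because it is later removed without acid.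

Step 5
Reactants: 8 (4S)-4-(tert-butyldimethylsilyloxy)-2,6,6-trimethylcyclohex-2-en-1-one
Product: 9 tert-butyldimethyl{[(1S)-3,5,5-trimethyl-4-methylidenecyclohex-2-en-1-yl]oxy}silane
Conditions: Cp2TiMe2 (2 equiv), toluene, 70 °C, dark
Reagents that add atoms: dimethyltitanocene (Cp2TiMe2), C[Ti](C)(C1C=CC=C1)C1C=CC=C1
Why: Petasis methylenation, in which thermally generated titanocene methylidene undergoes [2+2] cycloaddition and cycloreversion with the hindered ketone under non-basic conditions, should give the exocyclic diene without removing the γ-hydrogen at the carbinol centre, so the (S) configuration is kept.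

Step 6
Reactants: 5 C30 retro-polyenyl triflate; 9 tert-butyldimethyl{[(1S)-3,5,5-trimethyl-4-methylidenecyclohex-2-en-1-yl]oxy}silane (2 equiv)
Product: 10 tert-butyldimethylsilyl ether of the target
Conditions: Pd(OAc)2 (10 mol %), PPh3 (20 mol %), NaHCO3 (3 equiv), DMF, 50 °C, dark, argon
Reagents that add atoms: none
Why: Mizoroki–Heck alkenylation of a 1,3-diene: zerovalent palladium inserts into the C8–O bond of 5 with retention of the C8=C9 geometry, the alkenylpalladium species adds syn across the exocyclic C6=C7H2 of 9 so that C8 bonds to the terminal C7 and palladium sits on C6 as an η3-allyl over C6–C5–C4, and syn β-hydride elimination of a C7–H restores C6=C7 and gives the fully conjugated retro-polyene. The closest known reaction type is the Heck coupling of alkenyl triflates with conjugated dienes to give trienes. No ring is closed and no stereocentre is formed; the (S)-carbinol centre is remote from the reacting atoms and its silyl ether is not ionised by palladium. Regioselectivity for C7 over the trisubstituted ring carbon C4 follows from sterics, and elimination toward C7 is secured because C1 carries no hydrogen and loss of the C3 hydrogen would leave C7 saturated and the ring unconjugated with the polyene. The C6=C7 geometry is decided in the elimination, where the rotamer placing C8 on the side of the gem-dimethyl carbon C1 avoids the in-plane clash with the C5 methyl group, so the chain should end up syn to C1 as required.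

Step 7
Reactants: 10 tert-butyldimethylsilyl ether of the target
Product: 11 target, (3S)-2',3',4',5'-tetradehydro-4,5'-retro-β,β-caroten-3-ol
Conditions: Bu4NF (1 M in THF), THF, 0 °C → rt, dark
Reagents that add atoms: none
Why: Fluoride-mediated desilylation frees the allylic alcohol under non-acidic conditions, which matters because the C3 carbinol is allylic to the whole polyene and would ionise and dehydrate under acid, and the stereocentre is untouched.

Compound list

1 | all-trans-β-apo-8'-carotenal, (2E,4E,6E,8E,10E,12E,14E,16E)-2,6,11,15-tetramethyl-17-(2,6,6-trimethylcyclohex-1-en-1-yl)heptadeca-2,4,6,8,10,12,14,16-octaenal | CC1=C(C(C)(C)CCC1)/C=C/C(C)=C/C=C/C(C)=C/C=C/C=C(C)/C=C/C=C(C)/C=O | starting material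
2 | 4'-bromo-β-apo-8'-carotenal (1 with bromine on the ring CH2 next to the vinylic methyl carbon, racemic there) | CC1=C(C(C)(C)CCC1Br)/C=C/C(C)=C/C=C/C(C)=C/C=C/C=C(C)/C=C/C=C(C)/C=O | intermediate
3 | 3',4'-didehydro-β-apo-8'-carotenal (the all-E octaenal of 1 carrying a 2,6,6-trimethylcyclohexa-1,3-dien-1-yl ring) | CC1=C(C(C)(C)CC=C1)/C=C/C(C)=C/C=C/C(C)=C/C=C/C=C(C)/C=C/C=C(C)/C=O | intermediate
4 | potassium polyenolate of 3 in its retro form (all double bonds shifted by one position, ring as 2,6,6-trimethylcyclohexa-2,4-dien-1-ylidene, enolate oxygen on C8) | [K+].CC1=CC=CC(C)(C)\C1=C/C=C(C)/C=C/C=C(C)/C=C/C=C/C(C)=C/C=C/C(C)=C/[O-] | intermediate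
5 | C30 retro-polyenyl triflate, (1E,3E,5E,7E,9E,11E,13E,15E)-2,6,11,15-tetramethyl-17-(2,6,6-trimethylcyclohexa-2,4-dien-1-ylidene)heptadeca-1,3,5,7,9,11,13,15-octaen-1-yl trifluoromethanesulfonate, chain syn to the ring CMe2 carbon | CC1=CC=CC(C)(C)\C1=C/C=C(C)/C=C/C=C(C)/C=C/C=C/C(C)=C/C=C/C(C)=C/OS(=O)(=O)C(F)(F)F | intermediate
6 | 2,6,6-trimethylcyclohex-2-ene-1,4-dione (ketoisophorone) | CC1=CC(=O)CC(C)(C)C1=O | starting material
7 | (4S)-4-hydroxy-2,6,6-trimethylcyclohex-2-en-1-one | CC1=C[C@@H](O)CC(C)(C)C1=O | intermediate
8 | (4S)-4-(tert-butyldimethylsilyloxy)-2,6,6-trimethylcyclohex-2-en-1-one | CC1=C[C@@H](O[Si](C)(C)C(C)(C)C)CC(C)(C)C1=O | intermediate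
9 | tert-butyldimethyl{[(1S)-3,5,5-trimethyl-4-methylidenecyclohex-2-en-1-yl]oxy}silane (ring B diene) | CC1=C[C@@H](O[Si](C)(C)C(C)(C)C)CC(C)(C)C1=C | intermediate
10 | tert-butyldimethylsilyl ether of the target (all-trans retro-polyene, silyloxy group on the (S)-configured C3 of ring B) | CC1=CC=CC(C)(C)\C1=C/C=C(C)/C=C/C=C(C)/C=C/C=C/C(C)=C/C=C/C(C)=C/C=C1/C(C)=C[C@@H](O[Si](C)(C)C(C)(C)C)CC1(C)C | intermediate
11 | (3S)-2',3',4',5'-tetradehydro-4,5'-retro-β,β-caroten-3-ol: a (1S)-3,5,5-trimethylcyclohex-2-en-1-ol whose C4 is joined by an exocyclic double bond, through an all-trans tetramethyl-substituted C18 polyene chain, to a 2,6,6-trimethylcyclohexa-2,4-dien-1-ylidene ring, the chain syn to the CMe2 carbon at both rings | CC1=CC=CC(C)(C)\C1=C/C=C(C)/C=C/C=C(C)/C=C/C=C/C(C)=C/C=C/C(C)=C/C=C1/C(C)=C[C@@H](O)CC1(C)C | target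

Total step count: 7. Longest linear sequence: 5 steps (6 → 7 → 8 → 9 → 10 → 11); the other arm is 4 steps (1 → 3 → 5 → 10 → 11).

Steps most likely to fail

1. Step 6 (Heck coupling). Migratory insertion at the hindered exocyclic methylene may be too slow, so that the polyenylpalladium species decays, or the β-hydride elimination may give poor control of the C6=C7 geometry. The fallback makes the same bond by carbonyl alkenylation and dehydration; it sets out from 9 (with 5 unchanged) and comes back at 10. Hydroboration of the exocyclic methylene of 9 with 9-BBN (THF, rt) should give the B-alkyl borane F1, which is oxidised in the same flask (NaBO3·4H2O, water) to the primary alcohol F2; its epimers at ring carbon C6 are of no consequence. Dess–Martin periodinane (CH2Cl2, NaHCO3) then gives the aldehyde F3. Nozaki–Hiyama–Kishi coupling of F3 with triflate 5 (CrCl2, catalytic NiCl2, DMF, rt) forms the C7–C8 bond as the secondary allylic alcohol F4. Syn-dehydration with the Burgess reagent (THF, rt → 50 °C), which can only take the hydrogen on C6, gives 10.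

2. Step 2 (extended enol triflate). Deprotonation may occur at the methyl groups on C5', C9' or C13' instead of C2', the enolate may condense with unreacted aldehyde, or the triflate may decompose on handling. The fallback enolises under soft, amine-mediated conditions through an isolable intermediate; it sets out from 3 and comes back at 5. Et3SiOTf and Et3N (CH2Cl2, −78 → 0 °C) should convert 3, through its O-silylated polyenyl cation, into the triethylsilyl polyenol ether F5. Unlike the triflate, F5 can be freed from isomers by crystallisation or chromatography on deactivated alumina. CsF and PhNTf2 (DME, rt) then exchange silyl for triflyl to give 5.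

3. Step 1 (ring dehydrogenation). Bromination may attack the polyene chain or the chain methyl groups, or over-bromination may dominate. The fallback brings the ring diene in ready-made by Wittig olefination. It does not use 1: it sets out from commercial safranal (2,6,6-trimethylcyclohexa-1,3-diene-1-carbaldehyde, CC1=C(C=O)C(C)(C)CC=C1) and commercial crocetindial (2,6,11,15-tetramethylhexadeca-2,4,6,8,10,12,14-heptaenedial, O=C/C(C)=C/C=C/C(C)=C/C=C/C=C(C)/C=C/C=C(C)/C=O), and comes back at 3. NaBH4 (MeOH, 0 °C) reduces safranal to safranol F6, and Ph3P·HBr (MeOH, rt) converts it into the allylic phosphonium bromide F7. NaOMe generates the ylide F8, which is condensed with an excess of crocetindial (CH2Cl2/MeOH, rt) so that only one aldehyde reacts. The geometry of the new C7'=C8' bond is immaterial because that bond becomes single in 5.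

Further compounds

F1 | step 6 | 9-{[(4S)-4-(tert-butyldimethylsilyloxy)-2,6,6-trimethylcyclohex-2-en-1-yl]methyl}-9-borabicyclo[3.3.1]nonane | CC1=C[C@@H](O[Si](C)(C)C(C)(C)C)CC(C)(C)C1CB1C2CCCC1CCC2
F2 | step 6 | [(4S)-4-(tert-butyldimethylsilyloxy)-2,6,6-trimethylcyclohex-2-en-1-yl]methanol | CC1=C[C@@H](O[Si](C)(C)C(C)(C)C)CC(C)(C)C1CO
F3 | step 6 | (4S)-4-(tert-butyldimethylsilyloxy)-2,6,6-trimethylcyclohex-2-ene-1-carbaldehyde | CC1=C[C@@H](O[Si](C)(C)C(C)(C)C)CC(C)(C)C1C=O
F4 | step 6 | C7 carbinol: the retro-polyenyl chain of 5 bonded through C8 to the CH(OH) carbon that carries the (4S)-4-(tert-butyldimethylsilyloxy)-2,6,6-trimethylcyclohex-2-en-1-yl ring | CC1=CC=CC(C)(C)\C1=C/C=C(C)/C=C/C=C(C)/C=C/C=C/C(C)=C/C=C/C(C)=C/C(O)C1C(C)=C[C@@H](O[Si](C)(C)C(C)(C)C)CC1(C)C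
F5 | step 2 | triethylsilyl polyenol ether of 3 in its retro form | CC1=CC=CC(C)(C)\C1=C/C=C(C)/C=C/C=C(C)/C=C/C=C/C(C)=C/C=C/C(C)=C/O[Si](CC)(CC)CC
F6 | step 1 | safranol, (2,6,6-trimethylcyclohexa-1,3-dien-1-yl)methanol | CC1=C(CO)C(C)(C)CC=C1
F7 | step 1 | triphenyl[(2,6,6-trimethylcyclohexa-1,3-dien-1-yl)methyl]phosphonium bromide | CC1=C(C[P+](c2ccccc2)(c2ccccc2)c2ccccc2)C(C)(C)CC=C1.[Br-]
F8 | step 1 | triphenyl[(2,6,6-trimethylcyclohexa-1,3-dien-1-yl)methylidene]phosphorane | CC1=C(C=P(c2ccccc2)(c2ccccc2)c2ccccc2)C(C)(C)CC=C1
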